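The numbers in the tables are simulated from invented constants; the scatter is artificial.

Ask first how old the liquid is when it is read; I put that question to each set-up below.

| flask | substrate | remark | time |
|---|---|---|---|
| alder | 20 mM | run made earlier |  |
| ash | 10 mM | run made earlier |  |
| maple | 15 mM | run made earlier |  |
| south | 20 mM | everything together in a closed stirred flask, run for 5.0 h | 5.0 h |
| north-west | 20 mM | a single well-mixed tank run continuously and read at steady state, 5.0 h in it on average |  |
| north-east | 20 mM | a tube with plug flow, the mixed feed as stated, residence time 5.0 h | 5.0 h |
| east | 20 mM | a single well-mixed tank run continuously and read at steady state, 25.0 h in it on average |  |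

- alder (time / h: target / %, isomer of the product / %): 0.417: 17.7, 2.6; 1.00: 17.5, 10.4; 2.00: 16.6, 15.2; 5.00: 17.6, 18.4
- ash (time / h: target / %, isomer of the product / %): 0.250: 12.0, 0; 0.500: 17.6, 5.7; 1.33: 16.7, 13.5; 3.00: 18.3, 17.5
- maple (time / h: target / %, isomer of the product / %): 0.833: 18.0, 6.3; 1.50: 15.2, 13.4; 2.50: 16.7, 18.4; 3.00: 17.6, 15.8

(readings scatter by 1 percentage point)

- a species is counted by the substrate in it: one idle adduct counts as two
- amounts and yields of target count idle adduct too
- the stated concentrations are those of everything mixed, before any reaction; amounts are the same in each set-up
- what was read earlier has a scatter of 1 percentage point, one standard deviation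
- reactions considered so far: intermediate <-> target; target <-> isomer of the product; substrate -> intermediate; substrate + target <-> idle adduct
- the earlier runs were made in a closed, stirred flask
- in an amount of target, one idle adduct counts as one target

1. the set-up with the highest share of target in all that became target or isomer of the product, at the outlet or at the end ("none" if the first two lie within 2 percentage points) (south / north-west / north-east / east / none)
2. share of target in all that became target or isomer of the product, at the outlet or at the end, south
3. share of target in all that became target or isomer of the product, at the outlet or at the end, north-west
4. share of target in all that became target or isomer of the product, at the outlet or at the end, north-east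
5. share of target in all that became target or isomer of the product, at the outlet or at the end, east

Target came up first: alder at 0.417 h held 17.7% target and 2.6% isomer of the product. So young liquid is rich in target, and the share y = target/(target + isomer) falls towards an end share s (thermodynamic control). The latest readings of alder and ash, pooled, gave

s = 50.0%.

I took the excess of y over s to fade as e^(−λt). Alder's isomer, measured against its last reading, gave

λ = 0.916 h⁻¹.

After 5.0 h that left 0.51 percentage points of excess, so I put south and north-east at s. A tank spreads its ages exponentially about the mean stay τ, and the mean of the curve over those ages is

y = s + (1 − s)/(1 + λτ),

which gave north-west 59.0%. Putting the mean age into the curve instead would have left 0.51 points of excess, where the mean over the ages left 9 points.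

The weak link was λ, for alder's rested on a gap of 3.2 points with a scatter of 1 point. Ash against its last reading gave 1.30 h⁻¹, and maple against its highest gave 1.32 h⁻¹. The mean of the three is

λ = 1.18 h⁻¹,

and this fading rate of target's excess over its end share is what I carried. It gave north-west 57.2% and east 51.6%, a gap of 5.6 points, wider than the margin of 2 points.

The forecast also named north-west, but put it lower than I did, at 55%, with south and north-east at 49.5% and east at 51%: “North-west should be best, though its margin depends on the estimated rate constants.”

The flask gave north-west: south 47.7%, north-west 54.0%, north-east 47.7%, east 49.0%.

    intermediate ⇌ target (K = 0.250, k = 0.00374 s⁻¹)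
    target ⇌ isomer of the product (K = 1.10, k = 3.88 × 10⁻⁴ s⁻¹)
    substrate → intermediate (k = 8.65 × 10⁻⁴ s⁻¹)
    substrate + target ⇌ idle adduct, settled at all times (K = 97.7 M⁻¹)

North-west's 54.0% rests mainly on the undoing of isomer of the product into target: the same tank without that undoing gave 13.8%. Back-mixing is a part of its lead: the same run without it gave 47.7%. With south's 47.7% as end share and λ unchanged, the tank rule gives north-west 55.3%, and that tank read 54.0%. On east, with a mean stay of 25.0 h, the same rule gives 49.4%, and east read 49.0%.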